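## Structural features

The target (15) is an achiral dimer in which two C-methylated acylphloroglucinol units are joined by one methylene carbon. Ring A is a hexasubstituted benzene: C1' carries the 2-methylpropanoyl (isobutyryl) group, C2', C4' and C6' carry hydroxyls, C5' a methyl and C3' the bridge CH2. Ring B is the benzene ring of a 2,2-dimethylchroman-4-one with hydroxyls at C5 and C7, a methyl at C6 and the bridge at C8; the pyranone holds the quaternary carbon C2 and the C4 ketone. There is no stereocentre, so no stereochemical relationship has to be set. The fragile parts are the electron-rich phenolic rings (easily oxidised, above all as phenolates), the diarylmethane bridge (it can open and re-form through quinone methides in hot acid or alkali, which scrambles the two halves) and the chromanone (retro-oxa-Michael opening in strong base). The difficulty is regiochemical: in a phloroglucinol every ring carbon is activated, so acylation, annulation (6-methyl against 8-methyl chromanone) and bridging compete for almost equivalent sites, and the bridge must join two different rings without giving the two symmetrical dimers. The plan exploits the fact that the C6' hydroxyl is ortho to the isobutyryl carbonyl on C1' and the C5 hydroxyl is ortho (peri) to the C4 carbonyl on C4a. Without these two oxygens both rings are derivatives of 4-methylresorcinol, which has a single activated carbon at each stage, and the two ketones can later steer a metal to exactly the two C–H bonds that must become C–O bonds.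

## Logic of the disconnections

15 to 14: the three acetyl–oxygen bonds at C2'–O, C4'–O and C7–O are cut. The phenols must be capped during the oxidation, so this is a protecting-group adjustment with no gain in skeleton. The forward step must remove three hindered aryl esters without oxidising the polyphenolate and without disturbing the bridge or the chromanone.

14 to 12 (through 13): the aryl C–O bonds at C6' and C5 are cut. Each lies ortho to a ketone and is the only ortho C–H of that ketone once the oxygen is removed. The gain is that both rings fall back to the substitution pattern of 1, where no regiochemical choice remains. The forward step must metalate two C–H bonds that are each flanked by a methyl group, must tolerate a strong oxidant next to a diarylmethane, and needs the C2' oxygen capped so that the isobutyryl carbonyl can turn towards C6'–H.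

12 to 11: the same three acetyl–oxygen bonds are cut. The demand is complete acylation of three phenols that each have two ortho substituents, one of them hydrogen-bonded to the ketone.

11 to 8 and 3 (through 9 and 10): the C3'–CH2 bond is cut. The bridge carbon is already fixed on ring B, so only the cross-product can form. A one-pot condensation of 3, 6 and 7 would also give both symmetrical dimers, and this is the point where the assembly of 12 is improved. The gain is two monomers of similar size. The forward step must alkylate 3 at carbon, at its only activated position C3', and not at oxygen.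

8 to 6 and 7: the C8–CH2 and CH2–N bonds are cut. The gain is a stable, isolable carrier of the bridge carbon. The demand is aminomethylation of the ring at C8 and not alpha to the ketone at C3.

6 to 1 and 4 (through 5): the C4a–C4 acyl bond and the O1–C2 ether bond are cut. The forward step must acylate para to one hydroxyl and ortho to the other, then close the ring by conjugate addition of that ortho hydroxyl.

3 to 1 and 2: the C1'–C(=O) bond is cut. The demand is the same site selectivity as in the annulation, which the methyl group and the two hydroxyls of 1 secure.

## Other disconnections considered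

Alternative 1: The benzene ring of ring B is cut at C4a–C8a and C5–C6. In the forward direction the racemic cyclobutenone A1, which carries the protected ring A benzyl group on its sp3 carbon, is heated with ethoxyacetylene A2. Four-electron ring opening gives a vinylketene, [2+2] addition to the ynol ether gives a new cyclobutenone, a second opening and a six-electron electrocyclisation follow, and tautomerisation gives the phenol A3.
- In favour: the pericyclic sequence places all substituents of ring B, and its three oxygens arrive differentiated (free hydroxyl at C8a, ethyl ether at C5, silyl ether at C7). This answers the 6-methyl against 8-methyl question as firmly as the chosen plan does, so on regiochemical certainty it is the equal of the chosen plan. It needs no oxidant on an advanced intermediate, and on that point it is the better plan.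
- Against: A1 is the silyl enol ether of a disubstituted cyclobutane-1,3-dione bearing a very hindered benzyl group. Ring A must first be built with all oxygens, protected three times and turned into a benzylic electrophile. After A3 the sequence still needs acylation at C4a, oxa-Michael closure, removal of the C5 ethyl ether, desilylation and threefold debenzylation.
- Comparison: a thermal cascade without catalyst stands against a metal-catalysed C–H oxygenation. The cascade is less sensitive to the crowding around C5, but the route would be about twice as long as the seven steps chosen.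

Alternative 2: The chromanone acyl unit is cut at C4a–C4 and C3–C4. In the forward direction the ring B aryl iodide A4, carbon monoxide A5 and the alkenylboronate A6 are joined by Pd(OAc)2 and a bulky trialkylphosphine. Oxidative addition to zerovalent palladium, CO insertion, transmetalation and reductive elimination give the enone A7. Removal of the methoxymethyl group would then trigger oxa-Michael closure, and hydrogenolysis would free the five phenols.
- In favour: the site of bond formation is fixed by the C–I bond, which equals the chelation control of the chosen plan. The conditions are neutral to basic, so the bridge is not exposed to strong acid, and no late oxidation is needed; on functional-group safety at the key step it is the better plan.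
- Against: the iodide sits between two alkoxy groups on a hexasubstituted ring, so acyl transfer to a hindered alkenylboron partner is expected to be slow, and direct coupling without CO can compete. A4 also requires one phloroglucinol oxygen (C8a) to be told apart from the other two, which is the very regiochemical problem of this class. Six protecting groups are carried, and the debenzylation must spare two aryl ketones and the diarylmethane.
- Comparison: on step economy and protecting-group load it is clearly behind the chosen plan.

Alternative 3: Ring A is cut at C2'–C3' and C5'–C6'. In the forward direction the ketone A8, whose two alpha carbons carry the future bridge and the future C5' methyl, is acylated twice at carbon by malonyl dichloride A9, and enolisation gives the phloroglucinol A10. Acylation of the only free position C1' with 2 and debenzylation would finish the synthesis.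
- In favour: ring A arises with methyl, bridge and three oxygens in place, and the bridge carbon is part of the ketone chain. No diarylmethane coupling is needed and no symmetrical dimer can form, so on this point it is better than any bridging by a one-carbon electrophile, the chosen plan included. The final acylation has one site only, which equals the chosen plan.
- Against: ketones with alpha hydrogens and malonyl dichloride can close through oxygen to 4-hydroxypyran-2-ones instead of through carbon. A8 holds a second enolisable ketone (C3–H2 next to C4=O) and acid-labile benzyl ethers that would meet the hydrogen chloride set free. A8 itself needs the 5,7-dioxygenated 6-methyl chromanone, whose regiochemistry is not secured.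
- Comparison: a polar acylation cascade is cheap and metal-free, but its chemoselectivity is harder to steer than a chelation-directed C–H oxygenation, and the route is longer.

Key step: step 6

Remark on the chemistry: ring A is numbered from the isobutyryl-bearing carbon C1' and ring B by chromanone numbering. The target has no stereocentre. The bis-deoxy precursor 12 and its hydroxylation product 14 map atom for atom onto 15, so no structural correction is needed; the one change to the plan is the stepwise construction of the bridge of 12.

## Route

Step 1
Reactants: 1 4-methylresorcinol; 2 isobutyryl chloride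
Product: 3 1-(2,4-dihydroxy-5-methylphenyl)-2-methylpropan-1-one
Conditions: AlCl3 (2.5 equiv), CH2Cl2/MeNO2, 0 to 25 °C; then 1 M HCl
Reagents that add atoms: none
Why: Friedel–Crafts acylation of a resorcinol goes para to one hydroxyl and ortho to the other; the methyl group blocks the second such site and the position between the hydroxyls is hindered, so one ketone is expected.

Step 2
Reactants: 1 4-methylresorcinol; 4 3-methylbut-2-enoic acid
Product: 6 7-hydroxy-2,2,6-trimethylchroman-4-one, via open-chain aryl enone 5 (not isolated)
Conditions: P2O5/MeSO3H (1:10 w/w), 70 °C; then ice/H2O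
Reagents that add atoms: none
Why: Acylation by the mixed anhydride at the same ring carbon as in step 1 gives the 2-hydroxyaryl enone, and the ortho hydroxyl then adds to the beta carbon (6-endo oxa-Michael) to close the 2,2-dimethylchromanone, a standard annulation of resorcinols.

Step 3
Reactants: 6 7-hydroxy-2,2,6-trimethylchroman-4-one; 7 formaldehyde
Product: 8 8-[(dimethylamino)methyl]-7-hydroxy-2,2,6-trimethylchroman-4-one
Conditions: 7 (37% aq., 1.2 equiv), Me2NH (40% aq., 1.2 equiv), EtOH, 25 to 60 °C
Reagents that add atoms: dimethylamine, CNC
Why: Phenolic Mannich reaction: C8 is the only ring carbon ortho to the hydroxyl that is still free, and under free-amine conditions, without acid, the ring reacts in preference to the alpha carbon of the ketone.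

Step 4
Reactants: 8 8-[(dimethylamino)methyl]-7-hydroxy-2,2,6-trimethylchroman-4-one; 3 1-(2,4-dihydroxy-5-methylphenyl)-2-methylpropan-1-one
Product: 11 1-{2,4-dihydroxy-3-[(7-hydroxy-2,2,6-trimethyl-4-oxochroman-8-yl)methyl]-5-methylphenyl}-2-methylpropan-1-one, via ammonium iodide 9 (not isolated), via ortho-quinone methide 10 (not isolated)
Conditions: MeI (1.1 equiv), MeCN, 25 °C; evaporate; 3 (1.5 equiv), K2CO3 (2.5 equiv), MeCN, 60 °C; then 1 M HCl
Reagents that add atoms: none
Why: N-Methylation makes trimethylamine a leaving group, base releases the ortho-quinone methide, and the phenolate of 3 adds through C3', its only activated carbon (Mannich-base alkylation of phenols). Because the one-carbon unit is bound to ring B beforehand, neither symmetrical dimer has a direct path, and any O-adduct can revert to the quinone methide while the C-adduct cannot.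

Step 5
Reactants: 11 1-{2,4-dihydroxy-3-[(7-hydroxy-2,2,6-trimethyl-4-oxochroman-8-yl)methyl]-5-methylphenyl}-2-methylpropan-1-one
Product: 12 8-{[2,6-diacetoxy-3-methyl-5-(2-methylpropanoyl)phenyl]methyl}-2,2,6-trimethyl-4-oxochroman-7-yl acetate
Conditions: Ac2O (6 equiv), pyridine, DMAP (0.1 equiv), CH2Cl2, 25 to 40 °C
Reagents that add atoms: acetic anhydride, CC(=O)OC(C)=O
Why: DMAP-catalysed acylation is strong enough for phenols with two ortho substituents and for the hydrogen-bonded C2' hydroxyl. The three esters lower the electron density of both rings and free the isobutyryl carbonyl from its hydrogen bond.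

Step 6
Reactants: 12 8-{[2,6-diacetoxy-3-methyl-5-(2-methylpropanoyl)phenyl]methyl}-2,2,6-trimethyl-4-oxochroman-7-yl acetate
Product: 14 8-{[2,6-diacetoxy-4-hydroxy-3-methyl-5-(2-methylpropanoyl)phenyl]methyl}-5-hydroxy-2,2,6-trimethyl-4-oxochroman-7-yl acetate, via bis(trifluoroacetate) 13 (not isolated)
Conditions: [RuCl2(p-cymene)]2 (5 mol %), PhI(OCOCF3)2 (3 equiv), CF3CO2H/(CF3CO)2O (3:1), 80 °C; then THF/H2O, NaHCO3 (pH 7), 25 °C
Reagents that add atoms: phenyliodine bis(trifluoroacetate), O=C(OI(OC(=O)C(F)(F)F)c1ccccc1)C(F)(F)F (its trifluoroacetate ligands, which exchange with the solvent acid OC(=O)C(F)(F)F, supply the two new oxygen atoms)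
Why: This is the ketone-directed ortho C–H oxygenation of aryl ketones at divalent ruthenium, a known reaction of open-chain and cyclic aryl ketones, used here twice in one molecule. In the acid medium the chloride-bridged dimer becomes a ruthenium trifluoroacetate that binds each ketone oxygen, and carboxylate-assisted deprotonation forms a five-membered ruthenacycle at C6'–H on ring A and at C5–H on ring B. The trivalent iodine reagent oxidises the metallacycle to tetravalent ruthenium, and C–O reductive elimination releases the aryl trifluoroacetate and returns divalent ruthenium. The two labile esters of 13 are then cleaved at neutral pH, which should leave the three acetates in place. No ring is closed and no stereocentre is formed, so no closure mode and no stereocontrol element apply. The step needs site selectivity for one C–H per ketone, and the substrate secures it because the other ortho carbons (C2' and C8a) carry oxygen and no other C–H can reach the metal through a five-membered chelate. It also needs the rings, the bridge CH2 and the aryl methyls to survive the oxidant; the three acetates and the immediate trifluoroacetylation of each new phenol keep both rings electron-poor. Acetylation of the C2' oxygen removes the hydrogen bond that would hold the isobutyryl oxygen away from C6'–H, the chromanone carbonyl is held peri to C5–H by the ring, and Pd(OAc)2 with K2S2O8 in the same medium is the direct catalyst alternative because the two sites react independently.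

Step 7
Reactants: 14 8-{[2,6-diacetoxy-4-hydroxy-3-methyl-5-(2-methylpropanoyl)phenyl]methyl}-5-hydroxy-2,2,6-trimethyl-4-oxochroman-7-yl acetate
Product: 15 5,7-dihydroxy-2,2,6-trimethyl-8-{[2,4,6-trihydroxy-3-methyl-5-(2-methylpropanoyl)phenyl]methyl}chroman-4-one
Conditions: K2CO3 (3 equiv), degassed MeOH, Ar, 0 to 25 °C; then 1 M HCl
Reagents that add atoms: none
Why: Base-mediated transesterification of aryl acetates by methanol is fast at or below room temperature. Exclusion of air and a cold acidic quench should protect the polyphenolate and the bridge, and any ester exchanged for trifluoroacetate in step 6 is removed as well.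

## Compound list

1 | 4-methylresorcinol (4-methylbenzene-1,3-diol) | Cc1ccc(O)cc1O | starting material
2 | isobutyryl chloride (2-methylpropanoyl chloride) | CC(C)C(Cl)=O | starting material
3 | 1-(2,4-dihydroxy-5-methylphenyl)-2-methylpropan-1-one | Cc1cc(C(=O)C(C)C)c(O)cc1O | intermediate
4 | 3-methylbut-2-enoic acid | CC(C)=CC(=O)O | starting material
5 | 1-(2,4-dihydroxy-5-methylphenyl)-3-methylbut-2-en-1-one | CC(C)=CC(=O)c1cc(C)c(O)cc1O | intermediate (not isolated)
6 | 7-hydroxy-2,2,6-trimethylchroman-4-one | Cc1cc2C(=O)CC(C)(C)Oc2cc1O | intermediate
7 | formaldehyde | C=O | starting material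
8 | 8-[(dimethylamino)methyl]-7-hydroxy-2,2,6-trimethylchroman-4-one | CN(C)Cc1c(O)c(C)cc2C(=O)CC(C)(C)Oc12 | intermediate
9 | (7-hydroxy-2,2,6-trimethyl-4-oxochroman-8-yl)-N,N,N-trimethylmethanaminium iodide | C[N+](C)(C)Cc1c(O)c(C)cc2C(=O)CC(C)(C)Oc12.[I-] | intermediate (not isolated)
10 | 2,2,6-trimethyl-8-methylidene-2,3-dihydrochromene-4,7-dione (ortho-quinone methide) | C=C1C(=O)C(C)=CC2=C1OC(C)(C)CC2=O | intermediate (not isolated)
11 | 1-{2,4-dihydroxy-3-[(7-hydroxy-2,2,6-trimethyl-4-oxochroman-8-yl)methyl]-5-methylphenyl}-2-methylpropan-1-one | Cc1cc(C(=O)C(C)C)c(O)c(Cc2c(O)c(C)cc3c2OC(C)(C)CC3=O)c1O | intermediate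
12 | 8-{[2,6-diacetoxy-3-methyl-5-(2-methylpropanoyl)phenyl]methyl}-2,2,6-trimethyl-4-oxochroman-7-yl acetate | Cc1cc(C(=O)C(C)C)c(OC(C)=O)c(Cc2c(OC(C)=O)c(C)cc3c2OC(C)(C)CC3=O)c1OC(C)=O | intermediate (precursor of the key step)
13 | 8-{[2,6-diacetoxy-3-methyl-5-(2-methylpropanoyl)-4-(trifluoroacetoxy)phenyl]methyl}-2,2,6-trimethyl-4-oxo-5-(trifluoroacetoxy)chroman-7-yl acetate | Cc1c(OC(=O)C(F)(F)F)c(C(=O)C(C)C)c(OC(C)=O)c(Cc2c(OC(C)=O)c(C)c(OC(=O)C(F)(F)F)c3c2OC(C)(C)CC3=O)c1OC(C)=O | intermediate (not isolated)
14 | 8-{[2,6-diacetoxy-4-hydroxy-3-methyl-5-(2-methylpropanoyl)phenyl]methyl}-5-hydroxy-2,2,6-trimethyl-4-oxochroman-7-yl acetate | Cc1c(O)c(C(=O)C(C)C)c(OC(C)=O)c(Cc2c(OC(C)=O)c(C)c(O)c3c2OC(C)(C)CC3=O)c1OC(C)=O | intermediate (product of the key step)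
15 | 5,7-dihydroxy-2,2,6-trimethyl-8-{[2,4,6-trihydroxy-3-methyl-5-(2-methylpropanoyl)phenyl]methyl}chroman-4-one | Cc1c(O)c(Cc2c(O)c(C)c(O)c3c2OC(C)(C)CC3=O)c(O)c(C(=O)C(C)C)c1O | target

## Step count and risks

Total step count: 7. Longest linear sequence: 6 steps (steps 2, 3, 4, 5, 6 and 7, counted from 1); step 1 is a one-step side branch that joins at step 4.

Steps least certain to work:

**Step 6 (key step).**
- What may go wrong: slow or one-sided cyclometalation, because both C–H bonds are flanked by a methyl group and the ring A ketone is alpha-branched and twisted by its ortho acetate. Oxidation of the bridge methylene or alpha-oxygenation of the two enolisable ketones by the trivalent iodine reagent is also possible, as is exchange of acetate for trifluoroacetate in the hot acid medium.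
- Fallback: the two oxygens are brought in with the building blocks and no C–H oxygenation is used. It sets out from 2, 4 and 7 and comes back at 15. 2-Methylbenzene-1,3,5-triol F1 is C-acylated with 2 (AlCl3, CH2Cl2/MeNO2) to 2-methyl-1-(2,4,6-trihydroxy-3-methylphenyl)propan-1-one F2. F1 and 4 in P2O5/MeSO3H should give 5,7-dihydroxy-2,2,6-trimethylchroman-4-one F3. Here ring closure through either hydroxyl next to the new acyl group is possible, so a chromatographic separation of regioisomers must be accepted. F3 with 7 and dimethylamine gives the C8 Mannich base 8-[(dimethylamino)methyl]-5,7-dihydroxy-2,2,6-trimethylchroman-4-one F4, and MeI gives the ammonium iodide F5. K2CO3 in the presence of F2 releases the ortho-quinone methide 5-hydroxy-2,2,6-trimethyl-8-methylidene-2,3-dihydrochromene-4,7-dione F6, which F2 traps at its only free ring carbon to give 15 directly.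

**Step 4.**
- What may go wrong: slow loss of trimethylamine from an electron-poor phenolate, self-addition of the quinone methide, alkylation of 3 at oxygen, or exchange of the bridge that leads to symmetrical dimers.
- Fallback: the roles of the two rings are reversed. It sets out from 3 and comes back at 11. 3 with 7 and dimethylamine gives 1-{3-[(dimethylamino)methyl]-2,4-dihydroxy-5-methylphenyl}-2-methylpropan-1-one F7, and MeI gives the ammonium iodide F8. K2CO3 in the presence of 6 releases the quinone methide 5-hydroxy-2-methyl-6-methylidene-4-(2-methylpropanoyl)cyclohexa-2,4-dien-1-one F9, which 6 traps at C8 to give 11.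

**Step 2.**
- What may go wrong: conjugate addition of the arene to the unsaturated acid followed by lactonisation (a dihydrocoumarin pathway) in place of acylation, or acylation at the carbon between the two hydroxyls.
- Fallback: the chromanone is built by a Kabbe condensation, which has no such branch. It sets out from 1 and comes back at 6. 1 is acetylated at the same ring carbon (AcOH, BF3·OEt2, 90 °C) to 1-(2,4-dihydroxy-5-methylphenyl)ethan-1-one F10. Acetone and pyrrolidine (toluene, reflux) then give 6 through enamine aldol condensation and oxa-Michael closure.

**Step 7.**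
- What may go wrong: air oxidation of the polyphenolate, base-induced opening and re-closure of the methylene bridge that scrambles the two halves, or incomplete cleavage of the hindered C2' ester.
- Fallback: basic deprotection is avoided altogether by a change of protecting group. It sets out from 11 and comes back at 15, replacing steps 5 to 7. 11 is converted with (CF3CO)2O and pyridine into its tris(trifluoroacetate) F11. The oxygenation of step 6 in the same anhydride-containing medium should give the pentakis(trifluoroacetate) F12, and stirring F12 in methanol without added base should release 15.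

## Further compounds

F1 | step 6 | 2-methylbenzene-1,3,5-triol (2-methylphloroglucinol) | Cc1c(O)cc(O)cc1O
F2 | step 6 | 2-methyl-1-(2,4,6-trihydroxy-3-methylphenyl)propan-1-one | Cc1c(O)cc(O)c(C(=O)C(C)C)c1O
F3 | step 6 | 5,7-dihydroxy-2,2,6-trimethylchroman-4-one | Cc1c(O)cc2OC(C)(C)CC(=O)c2c1O
F4 | step 6 | 8-[(dimethylamino)methyl]-5,7-dihydroxy-2,2,6-trimethylchroman-4-one | CN(C)Cc1c(O)c(C)c(O)c2C(=O)CC(C)(C)Oc12
F5 | step 6 | (5,7-dihydroxy-2,2,6-trimethyl-4-oxochroman-8-yl)-N,N,N-trimethylmethanaminium iodide | C[N+](C)(C)Cc1c(O)c(C)c(O)c2C(=O)CC(C)(C)Oc12.[I-]
F6 | step 6 | 5-hydroxy-2,2,6-trimethyl-8-methylidene-2,3-dihydrochromene-4,7-dione | C=C1C(=O)C(C)=C(O)C2=C1OC(C)(C)CC2=O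
F7 | step 4 | 1-{3-[(dimethylamino)methyl]-2,4-dihydroxy-5-methylphenyl}-2-methylpropan-1-one | CN(C)Cc1c(O)c(C)cc(C(=O)C(C)C)c1O
F8 | step 4 | [2,6-dihydroxy-3-methyl-5-(2-methylpropanoyl)phenyl]-N,N,N-trimethylmethanaminium iodide | C[N+](C)(C)Cc1c(O)c(C)cc(C(=O)C(C)C)c1O.[I-]
F9 | step 4 | 5-hydroxy-2-methyl-6-methylidene-4-(2-methylpropanoyl)cyclohexa-2,4-dien-1-one | C=C1C(=O)C(C)=CC(C(=O)C(C)C)=C1O
F10 | step 2 | 1-(2,4-dihydroxy-5-methylphenyl)ethan-1-one | CC(=O)c1cc(C)c(O)cc1O
F11 | step 7 | 8-{[3-methyl-5-(2-methylpropanoyl)-2,6-bis(trifluoroacetoxy)phenyl]methyl}-2,2,6-trimethyl-4-oxochroman-7-yl trifluoroacetate | Cc1cc(C(=O)C(C)C)c(OC(=O)C(F)(F)F)c(Cc2c(OC(=O)C(F)(F)F)c(C)cc3c2OC(C)(C)CC3=O)c1OC(=O)C(F)(F)F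
F12 | step 7 | pentakis(trifluoroacetate) of 15 | Cc1c(OC(=O)C(F)(F)F)c(C(=O)C(C)C)c(OC(=O)C(F)(F)F)c(Cc2c(OC(=O)C(F)(F)F)c(C)c(OC(=O)C(F)(F)F)c3c2OC(C)(C)CC3=O)c1OC(=O)C(F)(F)F
A1 | alternative 1 | 4-{[2,4,6-tris(benzyloxy)-3-methyl-5-(2-methylpropanoyl)phenyl]methyl}-2-methyl-3-[(triisopropylsilyl)oxy]cyclobut-2-en-1-one (racemic) | CC1=C(O[Si](C(C)C)(C(C)C)C(C)C)C(Cc2c(OCc3ccccc3)c(C)c(OCc3ccccc3)c(C(=O)C(C)C)c2OCc2ccccc2)C1=O
A2 | alternative 1 | ethoxyacetylene (ethoxyethyne) | CCOC#C
A3 | alternative 1 | 1-{2,4,6-tris(benzyloxy)-3-{[4-ethoxy-6-hydroxy-3-methyl-2-[(triisopropylsilyl)oxy]phenyl]methyl}-5-methylphenyl}-2-methylpropan-1-one | CCOc1cc(O)c(Cc2c(OCc3ccccc3)c(C)c(OCc3ccccc3)c(C(=O)C(C)C)c2OCc2ccccc2)c(O[Si](C(C)C)(C(C)C)C(C)C)c1C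
A4 | alternative 2 | 1-{2,4,6-tris(benzyloxy)-3-{[2,4-bis(benzyloxy)-5-iodo-6-(methoxymethoxy)-3-methylphenyl]methyl}-5-methylphenyl}-2-methylpropan-1-one | Ic1c(OCOC)c(Cc2c(OCc3ccccc3)c(C)c(OCc3ccccc3)c(C(=O)C(C)C)c2OCc2ccccc2)c(OCc2ccccc2)c(C)c1OCc1ccccc1
A5 | alternative 2 | carbon monoxide | [C-]#[O+]
A6 | alternative 2 | 4,4,5,5-tetramethyl-2-(2-methylprop-1-en-1-yl)-1,3,2-dioxaborolane | CC(C)=CB1OC(C)(C)C(C)(C)O1
A7 | alternative 2 | 1-[4,6-bis(benzyloxy)-2-(methoxymethoxy)-5-methyl-3-{[2,4,6-tris(benzyloxy)-3-methyl-5-(2-methylpropanoyl)phenyl]methyl}phenyl]-3-methylbut-2-en-1-one | CC(C)=CC(=O)c1c(OCOC)c(Cc2c(OCc3ccccc3)c(C)c(OCc3ccccc3)c(C(=O)C(C)C)c2OCc2ccccc2)c(OCc2ccccc2)c(C)c1OCc1ccccc1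
A8 | alternative 3 | 5,7-bis(benzyloxy)-2,2,6-trimethyl-8-(3-oxopentyl)chroman-4-one | CCC(=O)CCc1c(OCc2ccccc2)c(C)c(OCc2ccccc2)c2c1OC(C)(C)CC2=O
A9 | alternative 3 | malonyl dichloride (propanedioyl dichloride) | O=C(Cl)CC(=O)Cl
A10 | alternative 3 | 5,7-bis(benzyloxy)-2,2,6-trimethyl-8-[(2,4,6-trihydroxy-3-methylphenyl)methyl]chroman-4-one | Cc1c(O)cc(O)c(Cc2c(OCc3ccccc3)c(C)c(OCc3ccccc3)c3c2OC(C)(C)CC3=O)c1O
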